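**Retrosynthetic overview**
1. The last disconnections are the C3 ester (half-ester 21 of (2E,4E)-muconic acid) and a C8/C9 acetonide; until then the lactone core carries C3 as a silyl ether.
2. The plan rests on one feature of the ten-membered lactone, the only ring: its ring oxygen O1 sits on C10, and C10 is followed directly by the two free carbinols C9–OH and C8–OH. This array is what a carboxylate leaves behind when it opens a trans C9–C10 epoxide of an erythro 2,3-epoxy alcohol at the carbon remote from the hydroxyl.
3. The key disconnection is therefore O1–C10, with inversion at C10, back to seco acid 14 (free C8–OH, (9R,10R)-epoxide); the ring closes by release of epoxide strain, not by acyl activation.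
4. 14 comes from a matched Sharpless epoxidation of bis-allylic alcohol 12 at C9=C10; C7–C8 and the C8 centre come from a catalytic asymmetric alkenylzinc addition of alkyne 8 to (E)-hex-2-enal; C3 comes from an auxiliary-controlled enolate hydroxylation of hex-5-ynoic acid.
5. Ring order: the lactone is formed in step 8; the dioxolane of steps 9–13 is only a protecting ring.

Key step: step 8

Remark: locants C2–C10 in the text follow the lactone numbering (O1 ring oxygen, C2 carbonyl, C10 propyl-bearing carbon), compound names use systematic numbering, and half-ester 21 is assumed not to be purchasable, so it is made in two steps.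

**Route**

Step 1
Reactants: 1 hex-5-ynoic acid; 2 (S)-4-benzyloxazolidin-2-one
Product: 4 (S)-4-benzyl-3-(hex-5-ynoyl)oxazolidin-2-one, via hex-5-ynoic pivalic anhydride 3 (not isolated)
Conditions: PivCl, Et3N, THF, −20 °C; then 2, LiCl, −20 °C → rt
Reagents that add atoms: none
Why: N-acylation of the oxazolidinone through a mixed pivalic anhydride (LiCl/Et3N variant) should occur at the unhindered hexynoyl carbonyl, and no stereocentre is formed.

Step 2
Reactants: 4 (S)-4-benzyl-3-(hex-5-ynoyl)oxazolidin-2-one
Product: 6 (S)-4-benzyl-3-[(S)-2-hydroxyhex-5-ynoyl]oxazolidin-2-one, via sodium Z-enolate of the imide 5 (not isolated)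
Conditions: NaN(SiMe3)2, THF, −78 °C; 2-(phenylsulfonyl)-3-phenyloxaziridine, −78 °C; AcOH quench
Reagents that add atoms: 2-(phenylsulfonyl)-3-phenyloxaziridine (Davis oxaziridine), O=S(=O)(c1ccccc1)N1OC1c1ccccc1
Why: Evans auxiliary-controlled enolate hydroxylation: the sodium-chelated Z-enolate takes electrophilic oxygen on the face opposite the benzyl group, which sets C3 as (S), and the imide is enolised in preference to the far less acidic alkyne C–H.

Step 3
Reactants: 6 (S)-4-benzyl-3-[(S)-2-hydroxyhex-5-ynoyl]oxazolidin-2-one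
Product: 7 methyl (S)-2-hydroxyhex-5-ynoate
Conditions: MeOMgBr (from MeMgBr, MeOH), MeOH/CH2Cl2, 0 °C; aq. NH4Cl
Reagents that add atoms: methanol, CO
Why: Magnesium-alkoxide transesterification: chelation of magnesium between the α-hydroxyl and the exocyclic carbonyl directs methoxide to that carbonyl, so the auxiliary is released for reuse and C3 is not epimerised.

Step 4
Reactants: 7 methyl (S)-2-hydroxyhex-5-ynoate
Product: 8 methyl (S)-2-[(tert-butyldimethylsilyl)oxy]hex-5-ynoate
Conditions: TBSCl, imidazole, DMF, rt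
Reagents that add atoms: tert-butyldimethylsilyl chloride, CC(C)(C)[Si](C)(C)Cl
Why: Imidazole-promoted silylation of a secondary alcohol; the base is too weak to enolise the ester, so C3 is retained.

Step 5
Reactants: 8 methyl (S)-2-[(tert-butyldimethylsilyl)oxy]hex-5-ynoate; 9 (E)-hex-2-enal
Product: 12 methyl (2S,5E,7S,8E)-2-[(tert-butyldimethylsilyl)oxy]-7-hydroxydodeca-5,8-dienoate, via E-alkenyl dicyclohexylborane 10 (not isolated), via E-alkenyl methyl zinc 11 (not isolated)
Conditions: Cy2BH (from BH3·SMe2, cyclohexene), toluene, 0 °C → rt; ZnMe2, −78 °C; (+)-MIB [(2R)-3-exo-morpholinoisoborneol] (5 mol%), 9 (1.5 equiv), −78 → −10 °C; aq. NH4Cl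
Reagents that add atoms: none
Why: Syn hydroboration of the terminal alkyne gives the (E)-alkenylborane, boron-to-zinc exchange gives the alkenylzinc, and the zinc aminoalkoxide of (+)-MIB (the antipode of the ligand that gives (S)-1-phenylpropan-1-ol from ZnEt2 and benzaldehyde) should catalyse its 1,2-addition to the Re face of the enal carbonyl, a catalytic asymmetric alkenylzinc addition that sets C8 while the ester and silyl ether stay inert.

Step 6
Reactants: 12 methyl (2S,5E,7S,8E)-2-[(tert-butyldimethylsilyl)oxy]-7-hydroxydodeca-5,8-dienoate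
Product: 13 methyl (2S,5E,7R)-2-[(tert-butyldimethylsilyl)oxy]-7-hydroxy-7-[(2R,3R)-3-propyloxiran-2-yl]hept-5-enoate
Conditions: Ti(OiPr)4 (1.0 equiv), D-(−)-diisopropyl tartrate (1.2 equiv), t-BuOOH (1.2 equiv, decane), 4 Å sieves, CH2Cl2, −20 °C
Reagents that add atoms: tert-butyl hydroperoxide, CC(C)(C)OO
Why: Sharpless asymmetric epoxidation in the matched sense of a kinetic resolution: with D-(−)-tartrate the C8 carbinol is the fast-reacting configuration only for C9=C10, so oxygen should go there to give the erythro (9R,10R) epoxy alcohol, while C6=C7 is mismatched and any C8 epimer would be epoxidised at C6=C7 and removed as a constitutional isomer.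

Step 7
Reactants: 13 methyl (2S,5E,7R)-2-[(tert-butyldimethylsilyl)oxy]-7-hydroxy-7-[(2R,3R)-3-propyloxiran-2-yl]hept-5-enoate
Product: 14 (2S,5E,7R)-2-[(tert-butyldimethylsilyl)oxy]-7-hydroxy-7-[(2R,3R)-3-propyloxiran-2-yl]hept-5-enoic acid
Conditions: Me3SnOH (6 equiv), 1,2-dichloroethane, 70 °C; cold dilute aq. KHSO4
Reagents that add atoms: trimethyltin hydroxide, C[Sn](C)(C)O
Why: Ester cleavage with Me3SnOH (tin-assisted hydroxide transfer to the acyl carbon under nearly neutral conditions) should spare the epoxy alcohol, the silyl ether and C3, which aqueous alkali would endanger through Payne rearrangement or epimerisation.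

Step 8
Reactants: 14 (2S,5E,7R)-2-[(tert-butyldimethylsilyl)oxy]-7-hydroxy-7-[(2R,3R)-3-propyloxiran-2-yl]hept-5-enoic acid
Product: 15 (3S,6E,8R,9R,10S)-3-[(tert-butyldimethylsilyl)oxy]-8,9-dihydroxy-10-propyl-3,4,5,8,9,10-hexahydro-2H-oxecin-2-one
Conditions: Ti(OiPr)4 (2 equiv), CH2Cl2, 14 added by syringe pump to 2 mM final concentration, rt → 35 °C; 10% aq. tartaric acid
Reagents that add atoms: none
Why: Proposed new method: Ti(OiPr)4 should exchange isopropoxide ligands for the C8 alkoxide and the C2 carboxylate of 14; the titanium held by O8 and the epoxide oxygen weakens the C10–O bond, and the tethered carboxylate oxygen (free, or carried by the second metal of an alkoxide-bridged titanium dimer, because one metal cannot bind the epoxide oxygen and also reach the rear of C10) attacks C10 anti to that bond in an SN2 opening. The closest known reaction type is the Ti(OiPr)4-mediated opening of 2,3-epoxy alcohols by carboxylic acids at the carbon remote from the hydroxyl, established between two molecules. The ten-membered lactone is closed by O1–C10 bond formation in a 10-endo-tet epoxide opening (both epoxide carbons become ring atoms and the epoxide oxygen stays outside as the C9 hydroxyl), driven by release of epoxide strain without acyl activation. C10 is the one new stereocentre and is set (S) by inversion of the (10R) epoxide carbon, whose configuration comes from the tartrate-controlled epoxidation of step 6, while C8 and C9 are retained. The step needs attack at C10 and not C9, and ring closure in preference to oligomerisation or opening by isopropoxide: the O8/epoxide chelate that directs nucleophiles to the distal carbon, the inductive and steric deactivation of C9 by the C8 oxygen, and the much higher strain of a nine-membered lactone holding an (E)-alkene should favour C10, and slow addition at high dilution should favour the intramolecular carboxylate over a second molecule and over the hindered isopropoxide.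

Step 9
Reactants: 15 (3S,6E,8R,9R,10S)-3-[(tert-butyldimethylsilyl)oxy]-8,9-dihydroxy-10-propyl-3,4,5,8,9,10-hexahydro-2H-oxecin-2-one
Product: 16 C8/C9 acetonide of 15 (cis-fused 2,2-dimethyl-1,3-dioxolane; C3 silyl ether kept; all centres arranged as in 15)
Conditions: 2,2-dimethoxypropane, PPTS (cat.), CH2Cl2, rt
Reagents that add atoms: 2,2-dimethoxypropane, COC(C)(C)OC
Why: Acid-catalysed acetal exchange; the erythro C8/C9 diol should close a cis-fused dioxolane readily, and PPTS is too mild to touch the silyl ether or the lactone.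

Step 10
Reactants: 16 C8/C9 acetonide of 15
Product: 17 C3 alcohol of 16 (free (S)-C3–OH; acetonide kept)
Conditions: Bu4NF, AcOH (1:1), THF, 0 °C → rt
Reagents that add atoms: none
Why: Fluoride-induced Si–O cleavage, buffered with AcOH so that the C3 alkoxide is protonated at once and can neither open the lactone nor epimerise C3.

Step 11
Reactants: 18 ethyl (E)-4-oxobut-2-enoate; 19 tert-butyl (triphenylphosphoranylidene)acetate
Product: 20 1-tert-butyl 6-ethyl (2E,4E)-hexa-2,4-dienedioate
Conditions: CH2Cl2, 0 °C → rt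
Reagents that add atoms: none
Why: Wittig olefination with an ester-stabilised ylide, which reacts only at the aldehyde and gives the (E)-alkene, so the (2E,4E)-diene diester should result.

Step 12
Reactants: 20 1-tert-butyl 6-ethyl (2E,4E)-hexa-2,4-dienedioate
Product: 21 (2E,4E)-6-(tert-butoxy)-6-oxohexa-2,4-dienoic acid
Conditions: LiOH (1.05 equiv), THF/H2O, 0 °C; then 1 M HCl to pH 3
Reagents that add atoms: lithium hydroxide, [Li+].[OH-]
Why: Saponification by acyl–oxygen cleavage distinguishes the unhindered ethyl ester from the tert-butyl ester, which resists hydroxide.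

Step 13
Reactants: 17 C3 alcohol of 16; 21 (2E,4E)-6-(tert-butoxy)-6-oxohexa-2,4-dienoic acid
Product: 22 C3 ester of 17 with 21 (tert-butyl ester and acetonide in place)
Conditions: EDC·HCl, DMAP (0.2 equiv), CH2Cl2, 0 °C → rt
Reagents that add atoms: none
Why: Steglich esterification (carbodiimide activation of 21 with DMAP acyl transfer) acylates the only free hydroxyl, and because the C3–O bond is not broken C3 stays (S).

Step 14
Reactants: 22 C3 ester of 17 with 21
Product: 23 (2E,4E)-6-{[(3S,6E,8R,9R,10S)-8,9-dihydroxy-2-oxo-10-propyl-3,4,5,8,9,10-hexahydro-2H-oxecin-3-yl]oxy}-6-oxohexa-2,4-dienoic acid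
Conditions: CF3CO2H/CH2Cl2/H2O (45:50:5), 0 °C → rt
Reagents that add atoms: none
Why: Brønsted-acid deprotection: the tert-butyl ester fragments by alkyl–oxygen cleavage to 2-methylpropene and the acetonide is hydrolysed, while the lactone, the dienoate ester and the stereocentres should not be affected by CF3CO2H at or below room temperature.

**Compound list**
1 | hex-5-ynoic acid | C#CCCCC(=O)O | starting material
2 | (S)-4-benzyloxazolidin-2-one | O=C1N[C@@H](Cc2ccccc2)CO1 | starting material
3 | hex-5-ynoic pivalic anhydride | C#CCCCC(=O)OC(=O)C(C)(C)C | intermediate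
4 | (S)-4-benzyl-3-(hex-5-ynoyl)oxazolidin-2-one | C#CCCCC(=O)N1[C@@H](Cc2ccccc2)COC1=O | intermediate
5 | sodium (Z)-enolate of 4 | C#CCC/C=C(\[O-])N1[C@@H](Cc2ccccc2)COC1=O.[Na+] | intermediate
6 | (S)-4-benzyl-3-[(S)-2-hydroxyhex-5-ynoyl]oxazolidin-2-one | C#CCC[C@H](O)C(=O)N1[C@@H](Cc2ccccc2)COC1=O | intermediate
7 | methyl (S)-2-hydroxyhex-5-ynoate | C#CCC[C@H](O)C(=O)OC | intermediate
8 | methyl (S)-2-[(tert-butyldimethylsilyl)oxy]hex-5-ynoate | C#CCC[C@H](O[Si](C)(C)C(C)(C)C)C(=O)OC | intermediate
9 | (E)-hex-2-enal | CCC/C=C/C=O | starting material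
10 | methyl (2S,5E)-2-[(tert-butyldimethylsilyl)oxy]-6-(dicyclohexylboranyl)hex-5-enoate | COC(=O)[C@@H](O[Si](C)(C)C(C)(C)C)CC/C=C/B(C1CCCCC1)C1CCCCC1 | intermediate
11 | (E)-alkenyl(methyl)zinc from 10 (BCy2 replaced by ZnMe) | COC(=O)[C@@H](O[Si](C)(C)C(C)(C)C)CC/C=C/[Zn]C | intermediate
12 | methyl (2S,5E,7S,8E)-2-[(tert-butyldimethylsilyl)oxy]-7-hydroxydodeca-5,8-dienoate | COC(=O)[C@@H](O[Si](C)(C)C(C)(C)C)CC/C=C/[C@@H](O)/C=C/CCC | intermediate
13 | methyl (2S,5E,7R)-2-[(tert-butyldimethylsilyl)oxy]-7-hydroxy-7-[(2R,3R)-3-propyloxiran-2-yl]hept-5-enoate | COC(=O)[C@@H](O[Si](C)(C)C(C)(C)C)CC/C=C/[C@@H](O)[C@H]1O[C@@H]1CCC | intermediate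
14 | (2S,5E,7R)-2-[(tert-butyldimethylsilyl)oxy]-7-hydroxy-7-[(2R,3R)-3-propyloxiran-2-yl]hept-5-enoic acid | OC(=O)[C@@H](O[Si](C)(C)C(C)(C)C)CC/C=C/[C@@H](O)[C@H]1O[C@@H]1CCC | intermediate
15 | (3S,6E,8R,9R,10S)-3-[(tert-butyldimethylsilyl)oxy]-8,9-dihydroxy-10-propyl-3,4,5,8,9,10-hexahydro-2H-oxecin-2-one | CCC[C@@H]1OC(=O)[C@@H](O[Si](C)(C)C(C)(C)C)CC/C=C/[C@@H](O)[C@H]1O | intermediate
16 | C8/C9 acetonide of 15 (cis-fused 2,2-dimethyl-1,3-dioxolane) | CCC[C@@H]1OC(=O)[C@@H](O[Si](C)(C)C(C)(C)C)CC/C=C/[C@H]2OC(C)(C)O[C@@H]12 | intermediate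
17 | C3 alcohol of 16 | CCC[C@@H]1OC(=O)[C@@H](O)CC/C=C/[C@H]2OC(C)(C)O[C@@H]12 | intermediate
18 | ethyl (E)-4-oxobut-2-enoate | CCOC(=O)/C=C/C=O | starting material
19 | tert-butyl (triphenylphosphoranylidene)acetate | CC(C)(C)OC(=O)C=P(c1ccccc1)(c1ccccc1)c1ccccc1 | starting material
20 | 1-tert-butyl 6-ethyl (2E,4E)-hexa-2,4-dienedioate | CCOC(=O)/C=C/C=C/C(=O)OC(C)(C)C | intermediate
21 | (2E,4E)-6-(tert-butoxy)-6-oxohexa-2,4-dienoic acid | OC(=O)/C=C/C=C/C(=O)OC(C)(C)C | intermediate
22 | C3 ester of 17 with 21 | CCC[C@@H]1OC(=O)[C@@H](OC(=O)/C=C/C=C/C(=O)OC(C)(C)C)CC/C=C/[C@H]2OC(C)(C)O[C@@H]12 | intermediate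
23 | (2E,4E)-6-{[(3S,6E,8R,9R,10S)-8,9-dihydroxy-2-oxo-10-propyl-3,4,5,8,9,10-hexahydro-2H-oxecin-3-yl]oxy}-6-oxohexa-2,4-dienoic acid | CCC[C@@H]1OC(=O)[C@@H](OC(=O)/C=C/C=C/C(=O)O)CC/C=C/[C@@H](O)[C@H]1O | target

**Step count**
Total: 14 steps. Longest linear sequence: 12 steps (steps 1–10, 13, 14); steps 11 and 12 form the side branch to 21.

**Steps most likely to fail**

Step 8 (the untested ring closure). The carboxylate may fail to reach C10 through a ten-membered transition state, so that oligomerisation between molecules, opening by isopropoxide or attack at C9 takes over. The fallback sets out from 13 and returns at 16, using only established reactions. The epoxide of 13 is opened between two molecules with pivalic acid and Ti(OiPr)4 (attack at C10 with inversion) to give methyl (2S,5E,7R,8R,9S)-2-[(tert-butyldimethylsilyl)oxy]-7,8-dihydroxy-9-(pivaloyloxy)dodec-5-enoate F1. 2,2-Dimethoxypropane/PPTS converts the diol into the acetonide pivalate methyl ester F2. LiOH in warm aqueous MeOH/THF removes both the methyl ester and the pivalate to give the hydroxy acid acetonide F3. Yamaguchi macrolactonisation (2,4,6-trichlorobenzoyl chloride, Et3N, THF; then DMAP, toluene, high dilution, 80 °C) passes through the mixed trichlorobenzoic anhydride F4 and closes the lactone by acyl activation with retention at C10, giving 16.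

Step 5. Facial selectivity at C8 may be poor with this functionalised alkenylzinc and an enal, and methyl transfer from zinc may compete.

Step 7. The epoxy alcohol may be lost during ester cleavage through Payne rearrangement or hydroxide opening at 70 °C. The fallback sets out from 12 and returns at 14, cleaving the methyl ester before the epoxide exists. LiOH (THF/H2O, 0 °C) converts 12 into (2S,5E,7S,8E)-2-[(tert-butyldimethylsilyl)oxy]-7-hydroxydodeca-5,8-dienoic acid F5. TIPSCl/Et3N silylates only the carboxyl group to give the triisopropylsilyl ester F6. The epoxidation of step 6 is run on F6 to give the epoxy alcohol triisopropylsilyl ester F7. The silyl ester is then hydrolysed with K2CO3 in aqueous MeOH at 0 °C, conditions under which the epoxy alcohol and the C3 silyl ether should survive, to give 14.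

**Further compounds**
F1 | step 8 | methyl (2S,5E,7R,8R,9S)-2-[(tert-butyldimethylsilyl)oxy]-7,8-dihydroxy-9-(pivaloyloxy)dodec-5-enoate | CCC[C@H](OC(=O)C(C)(C)C)[C@H](O)[C@H](O)/C=C/CC[C@H](O[Si](C)(C)C(C)(C)C)C(=O)OC
F2 | step 8 | 7,8-O-isopropylidene acetal of F1 | CCC[C@H](OC(=O)C(C)(C)C)[C@@H]1OC(C)(C)O[C@@H]1/C=C/CC[C@H](O[Si](C)(C)C(C)(C)C)C(=O)OC
F3 | step 8 | hydroxy acid from F2 (free secondary hydroxyl at the propyl-bearing carbon, free carboxylic acid, acetonide kept) | CCC[C@H](O)[C@@H]1OC(C)(C)O[C@@H]1/C=C/CC[C@H](O[Si](C)(C)C(C)(C)C)C(=O)O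
F4 | step 8 | mixed anhydride of F3 with 2,4,6-trichlorobenzoic acid | CCC[C@H](O)[C@@H]1OC(C)(C)O[C@@H]1/C=C/CC[C@H](O[Si](C)(C)C(C)(C)C)C(=O)OC(=O)c1c(Cl)cc(Cl)cc1Cl
F5 | step 7 | (2S,5E,7S,8E)-2-[(tert-butyldimethylsilyl)oxy]-7-hydroxydodeca-5,8-dienoic acid | OC(=O)[C@@H](O[Si](C)(C)C(C)(C)C)CC/C=C/[C@@H](O)/C=C/CCC
F6 | step 7 | triisopropylsilyl ester of F5 | CC(C)[Si](OC(=O)[C@@H](O[Si](C)(C)C(C)(C)C)CC/C=C/[C@@H](O)/C=C/CCC)(C(C)C)C(C)C
F7 | step 7 | triisopropylsilyl ester of 14 | CC(C)[Si](OC(=O)[C@@H](O[Si](C)(C)C(C)(C)C)CC/C=C/[C@@H](O)[C@H]1O[C@@H]1CCC)(C(C)C)C(C)C
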